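The earlier runs and the new flask come from a simulation with constants of no real substance, and the scatter is random.

What is not in chains at the last zeta reading, 46.0% of the charge, began our dispute, since the readings do not say what becomes of it.

all flasks: initiator 50 µM
- zeta: free monomer 16 mM; run made earlier
- epsilon: free monomer 78 mM; run made earlier
- violet: free monomer 14 mM; time 25 min
- red: free monomer 60 mM; time 25 min

| run | time / min | monomer in chains / % |
|---|---|---|
| zeta | 1.50 | 17 |
| zeta | 4.00 | 42 |
| zeta | 8.00 | 53 |
| zeta | 12.0 | 54 |
| epsilon | 1.50 | 29 |
| epsilon | 4.00 | 50 |
| epsilon | 8.00 | 63 |
| epsilon | 12.0 | 66 |

(scatter of a reading: 1.5 percentage points)

- the average divides the monomer in chains by the number of chains begun, living and dead together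
- the earlier runs were read with a standard deviation of 1.5 percentage points
- the earlier runs do not show the number of chains; that part of a forecast is a guess

1. which of the two ends with the longer chains by the average number of monomer units in a chain (chains begun, living or dead) ("neither" if they lie within 10%) (violet / red / neither)
2. average number of monomer units in a chain (chains begun, living or dead) at the end, violet
3. average number of monomer units in a chain (chains begun, living or dead) at the end, red

We agreed on a frame. For violet, c(free monomer) over c(initiator) at the start is 280, and for red it is 1200; this is the charge ratio. If each initiator begins one chain, which is a guess, the average length is the charge ratio times the share of the charge in chains, so our quarrel concerned that share.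

The forecast's maker held the share flat: “both runs finish by about 15 minutes, so 25 minutes means the plateau”. The forecast therefore says red, with 150 for violet (range 105 to 250) and 780 for red (range 480 to 1150).

I doubted the flatness. Zeta's last step was 1 percentage point, less than the scatter of 1.5 points, so a step of that size downward also fits the readings. As a steady loss, that is 0.0400 mM min⁻¹. Taking the same loss over to violet and red, which is my guess, it removes 10.4 units per chain between 12.0 min and 25 min, so my own numbers, unlike the forecast's, are 140 for violet and 770 for red.

The flask gives red, with 110 for violet and 826 for red.

monomer in chains + living end → free monomer + living end, rate k1*[living end] as long as [monomer in chains] is above zero (k = 0.200 s⁻¹); free monomer + initiator → spent initiator (k = 0.330 M⁻¹ s⁻¹); free monomer → uncatalysed product (k = 0.00130 s⁻¹); free monomer + initiator → living end + monomer in chains (k = 6.90 M⁻¹ s⁻¹); free monomer + living end → monomer in chains + living end, rate k5*[living end]*[free monomer] (k = 79.0 M⁻¹ s⁻¹) The forecast is right on red but 1.36 times too high on violet, and my number is high there too. Violet's share falls from 49.1% at 12.5 min to 37.4% at 25.0 min, and the charge ratio times the later share gives 105. Red's share goes from 67.2% to 65.7% between the same times, so the flat view holds for red over that stretch. Violet recharged with 56 mM of free monomer has a charge ratio of 1120 and ends with 65.1% in chains, so the same reckoning gives 729, and the average in that flask is 764.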